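**Retrosynthetic overview**

1. Numbering: ring A = C1, C10, C11(Me)=C12, C13, C14(iPr); the ten-membered ring = C1–C10 with an oxygen bridge C4–O–C7. Target 46 ⇐ C8 ketone 34 (reagent-controlled reduction, urocanoylation, C3 CH2OTBS → CO2Me, ketal → hemiketal).
2. The strategy rests on C10, the allylic stereocentre of ring A next to C11=C12, which carries the C9–C8 arm: C8(=O)–C9–C10–C11=C12 is a γ,δ-unsaturated ketone. 34 ⇐ exocyclic enol ether 33 by a [3,3] shift (C9–C10 made, O–C12 broken) that contracts a twelve-membered oxacycle to the ten-membered carbocycle; 33 ⇐ lactone 32 by methylenation.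
3. 32 ⇐ ynone macrolactone 29 by semi-hydrogenation and in-ring ketalisation (closes the dihydrofuran, fixes C4); 29 ⇐ seco acid 24 by macrolactonisation at the C12 carbinol.
4. 24 ⇐ syn-aldol union at C3–C4 of ring A imide 13 with ynal 19 (C3 by auxiliary); 19 ⇐ a pyruvate ester and 3,3-diethoxypropyne (C7 by asymmetric alkynylation).
5. 13 ⇐ (S)-carvone (C14 from the pool, C1 by trans-allylation, C12 by epoxidation and Wharton transposition). Ring order: ring A → twelve-membered lactone → dihydrofuran → ten-membered ring.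

Key step: step 23

Assumption: step 10 is written for the amino alcohol enantiomer that gives the (S) carbinol; a first run would show which one that is.

Remark on notation: in the SMILES strings the cyclopentadienyl ligands on titanium are drawn as σ-bonded C5H5 rings, and Cp2Ti(μ-Cl)(μ-CH2)AlMe2 is drawn with its chloride on titanium only, the Cl→Al bridge bond being left out.

**Route**

Step 1
Reactants: 1 (S)-(+)-carvone
Product: 2 (S)-carvotanacetone
Conditions: H2 (1 atm), RhCl(PPh3)3 (2 mol %), PhMe, rt
Reagents that add atoms: none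
Why: Homogeneous hydrogenation with RhCl(PPh3)3 should saturate only the unhindered 1,1-disubstituted isopropenyl alkene and leave the trisubstituted conjugated enone, so that C14 is taken unchanged from the chiral pool.

Step 2
Reactants: 2 (S)-carvotanacetone; 3 allyl bromide
Product: 4 trans-6-allyl enone
Conditions: LiN(iPr)2, THF, –78 °C; then 3, DMPU, –78 → –20 °C
Reagents that add atoms: none
Why: Kinetic deprotonation at the α′ methylene gives the cross-conjugated lithium enolate, whose allylation (ketone enolate alkylation) should occur anti to the neighbouring isopropyl group and so set C1 trans to C14.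

Step 3
Reactants: 4 trans-6-allyl enone
Product: 5 epoxy ketone
Conditions: H2O2 (30% aq.), NaOH (cat.), MeOH, 0 °C
Reagents that add atoms: hydrogen peroxide OO
Why: Weitz–Scheffer nucleophilic epoxidation should proceed by axial attack of hydroperoxide at C12 on the face anti to the equatorial C14 isopropyl group, which places the epoxide oxygen cis to the C1 allyl arm and leaves the isolated allyl alkene untouched.

Step 4
Reactants: 5 epoxy ketone
Product: 7 ring A carbinol (1S,4R,5R)-2-methyl-5-(propan-2-yl)-4-(prop-2-en-1-yl)cyclohex-2-en-1-ol, via epoxy hydrazone 6 (not isolated)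
Conditions: N2H4·H2O, AcOH (cat.), MeOH, 0 °C → rt, under argon
Reagents that add atoms: none
Why: Wharton transposition: the epoxy hydrazone should fragment with loss of N2, which moves the oxygen to C12 with retention of the C–O configuration set in step 3 and the alkene to C10=C11, air being excluded so that no diimide reduces the allyl group.

Step 5
Reactants: 7 ring A carbinol
Product: 8 C12 silyl ether
Conditions: TBSCl, imidazole, DMF, rt
Reagents that add atoms: tert-butyldimethylsilyl chloride CC(C)(C)[Si](C)(C)Cl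
Why: Standard silylation of the only hydroxyl masks C12–OH through the oxidation and boron aldol steps and leaves it removable by fluoride.

Step 6
Reactants: 8 C12 silyl ether
Product: 10 primary alcohol, via alkylborane 9 (not isolated)
Conditions: 9-BBN, THF, 0 °C → rt; then NaOH (aq.), H2O2 (30%), 0 °C
Reagents that add atoms: hydrogen peroxide OO
Why: Anti-Markovnikov hydroboration–oxidation, in which 9-BBN should add to the monosubstituted terminal alkene far faster than to the trisubstituted ring alkene.

Step 7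
Reactants: 10 primary alcohol
Product: 11 carboxylic acid
Conditions: TEMPO (cat.), PhI(OAc)2, MeCN/H2O (1:1), rt
Reagents that add atoms: water O
Why: Oxoammonium (TEMPO) oxidation should take the primary alcohol through the aldehyde hydrate to the acid without touching the alkene or the secondary silyl ether.

Step 8
Reactants: 11 carboxylic acid
Product: 13 ring A imide, via pivalic mixed anhydride 12 (not isolated)
Conditions: PivCl, Et3N, THF, –20 °C; then LiCl, (R)-4-benzyl-1,3-oxazolidin-2-one, –20 °C → rt
Reagents that add atoms: (R)-4-benzyl-1,3-oxazolidin-2-one O=C1N[C@H](Cc2ccccc2)CO1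
Why: N-Acylation of the auxiliary through the mixed anhydride, which the oxazolidinone should attack at the less hindered carbonyl.

Step 9
Reactants: 14 pyruvic acid
Product: 15 2-(trimethylsilyl)ethyl pyruvate
Conditions: 2-(trimethylsilyl)ethanol, DCC, DMAP (cat.), CH2Cl2, 0 °C → rt
Reagents that add atoms: 2-(trimethylsilyl)ethanol C[Si](C)(C)CCO
Why: Steglich esterification installs an ester that fluoride will later cleave together with the silyl ethers.

Step 10
Reactants: 15 2-(trimethylsilyl)ethyl pyruvate; 16 3,3-diethoxyprop-1-yne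
Product: 17 (S) tertiary propargylic alcohol
Conditions: Zn(OTf)2 (20 mol %), threo-2-(dimethylamino)-1-(4-nitrophenyl)-3-(tert-butyldimethylsilyloxy)propan-1-ol (22 mol %; the single enantiomer that gives 17), Et3N (30 mol %), PhMe, rt → 50 °C
Reagents that add atoms: none
Why: Catalytic enantioselective alkynylation of an α-keto ester, in which the amino alcohol ligand on zinc should steer the in-situ metalated alkyne to one face of the activated ketone and so set C7 as (S).

Step 11
Reactants: 17 (S) tertiary propargylic alcohol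
Product: 18 hydroxy ynal
Conditions: HCO2H (88% aq.), rt
Reagents that add atoms: water O
Why: Acid hydrolysis of the propargylic diethyl acetal should free the aldehyde, the ester-flanked tertiary carbinol being too electron-poor to ionise at room temperature.

Step 12
Reactants: 18 hydroxy ynal
Product: 19 silylated ynal
Conditions: TESOTf, 2,6-lutidine, CH2Cl2, –78 °C
Reagents that add atoms: triethylsilyl trifluoromethanesulfonate CC[Si](CC)(CC)OS(=O)(=O)C(F)(F)F
Why: Silyl triflate silylation of the hindered tertiary alcohol removes the only protic group that could quench the boron enolate of the next step.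

Step 13
Reactants: 13 ring A imide; 19 silylated ynal
Product: 21 syn-aldol adduct, via boron enolate 20 (not isolated)
Conditions: 13, Bu2BOTf, iPr2NEt, CH2Cl2, –78 → 0 °C; then 19, –78 → –20 °C; then pH 7 buffer, MeOH, H2O2 (30%), 0 °C
Reagents that add atoms: none
Why: Evans syn-aldol through the Z boron enolate and a chair Zimmerman–Traxler transition state, in which the (R)-benzyl auxiliary should direct the ynal to the enolate face that gives the required configuration at C3 (the C4 carbinol, formed syn, is oxidised later).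

Step 14
Reactants: 21 syn-aldol adduct
Product: 22 1,3-diol
Conditions: NaBH4, THF/H2O (4:1), 0 °C → rt
Reagents that add atoms: none
Why: Borohydride reduction of the activated N-acyl oxazolidinone should free the C3 hydroxymethyl group and the auxiliary while the hindered α-quaternary ester and the alkyne stay intact.

Step 15
Reactants: 22 1,3-diol
Product: 23 acetonide
Conditions: 2,2-dimethoxypropane, PPTS (cat.), CH2Cl2, rt
Reagents that add atoms: 2,2-dimethoxypropane COC(C)(C)OC
Why: Acetonide formation masks the C4 carbinol and the C3 hydroxymethyl group as one fluoride-stable unit so that only C12–OH can be acylated in the ring closure.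

Step 16
Reactants: 23 acetonide
Product: 24 seco acid
Conditions: Bu4NF (5 equiv), THF, 0 → 40 °C; then sat. aq. NH4Cl
Reagents that add atoms: none
Why: Fluoride should cleave in one operation the C12 silyl ether, the C7 silyl ether and the 2-(trimethylsilyl)ethyl ester (β-elimination to ethene), leaving the acetonide.

Step 17
Reactants: 24 seco acid
Product: 26 twelve-membered alkyne macrolactone, via mixed anhydride 25 (not isolated)
Conditions: 2,4,6-Cl3C6H2COCl, Et3N, THF, rt; then slow addition to DMAP, PhMe, 70 °C (final 1 mM)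
Reagents that add atoms: none
Why: Yamaguchi macrolactonisation, in which the secondary allylic C12 hydroxyl should be the only acyl acceptor (C7–OH is tertiary, C4–O is masked) and the cis relation of C12–O and C1–C2 on ring A lets the chain span the ring.

Step 18
Reactants: 26 twelve-membered alkyne macrolactone
Product: 27 triol
Conditions: PPTS, MeOH, 40 °C
Reagents that add atoms: none
Why: Acid-catalysed transketalisation removes the acetonide, and the linear alkyne keeps the freed C4 hydroxyl away from the lactone carbonyl so that no translactonisation can occur.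

Step 19
Reactants: 27 triol
Product: 28 primary silyl ether
Conditions: TBSCl (1.1 equiv), imidazole, CH2Cl2, 0 °C
Reagents that add atoms: tert-butyldimethylsilyl chloride CC(C)(C)[Si](C)(C)Cl
Why: Silylation should be selective for the primary hydroxyl over the secondary propargylic and the tertiary ones, giving the titanium-stable C3 substituent.

Step 20
Reactants: 28 primary silyl ether
Product: 29 ynone
Conditions: Dess–Martin periodinane, NaHCO3, CH2Cl2, 0 °C → rt
Reagents that add atoms: none
Why: Dess–Martin oxidation of the secondary propargylic alcohol gives the C4 ketone under buffered, non-basic conditions that should avoid β-elimination of the silyloxy group and epimerisation at C3.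

Step 21
Reactants: 29 ynone
Product: 32 methyl ketal lactone, via cis-enone 30 (not isolated), via hemiketal 31 (not isolated)
Conditions: H2 (1 atm), Pd/CaCO3 poisoned with Pb(OAc)2 (Lindlar catalyst), quinoline, PhMe, rt; filter, concentrate; then MeOH, PPTS (cat.), 0 °C → rt
Reagents that add atoms: methanol CO
Why: Lindlar semi-hydrogenation gives the cis-enone, whose C7 hydroxyl should add to the C4 ketone to give the bridged hemiketal (inside the macrocycle only the dihydrofuran with C3 and C8 on the same face is unstrained, so C7 sets C4), and acid-catalysed exchange through the oxocarbenium ion then gives the methyl ketal.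

Step 22
Reactants: 32 methyl ketal lactone
Product: 33 exocyclic enol ether
Conditions: Cp2Ti(μ-Cl)(μ-CH2)AlMe2 (3 equiv), pyridine (cat.), THF/PhMe, –40 °C → rt; then 15% aq. NaOH; filtration through basic Al2O3
Reagents that add atoms: Cp2Ti(μ-Cl)(μ-CH2)AlMe2 C[Al](C)C[Ti](Cl)(C1C=CC=C1)C1C=CC=C1
Why: Tebbe methylenation of the lactone carbonyl through an oxatitanacyclobutane is non-basic and should spare the ketal, the silyl ether and the alkenes, which is why C3 is carried as a silyloxymethyl group and not as an ester.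

Step 23
Reactants: 33 exocyclic enol ether
Product: 34 C8 ketone of the oxa-bridged ten-membered carbocycle
Conditions: PhMe (5 mM, degassed), 2,6-di-tert-butyl-4-methylpyridine (0.2 equiv), base-washed sealed tube, 140 °C
Reagents that add atoms: none
Why: Heating should trigger a concerted, suprafacial [3,3]-sigmatropic shift through the six-atom array C9=C8–O–C12–C11=C10: the C9–C10 bond forms as the O–C12 bond breaks, the alkene moves to C11=C12 and C8 becomes the ketone. The closest known reaction type is the Claisen rearrangement of 2-methylene oxacycles made from lactones by titanium methylenation, run here in its ring-contracting mode. The ten-membered carbocycle (C1–C10) is closed by contraction of the existing twelve-membered oxacycle through a bicyclic, probably boat-like, six-centre transition state and not by end-to-end cyclisation, so no high dilution is needed. The one new stereocentre, C10, is controlled by 1,3-chirality transfer from C12: because the allyl unit lies in ring A, C9 must bond to the ring face that carried the oxygen, the face that already holds C2 at C1, which gives the cis ring fusion. The step needs only a clean thermal pericyclic path, which is secured by the quaternary C7 (the enol ether cannot isomerise into the ring), by C9 being an unsubstituted methylene (no enol ether geometry to control) and by the base-buffered medium that protects enol ether and ketal from acid.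

Step 24
Reactants: 34 C8 ketone
Product: 35 C8 (S) alcohol
Conditions: (R)-2-methyl-CBS-oxazaborolidine (0.3 equiv), catecholborane (2 equiv), PhMe, –78 → –40 °C; then MeOH, aq. NaOH
Reagents that add atoms: none
Why: Corey–Bakshi–Shibata reduction, in which the catalyst should distinguish the quaternary C7 side from the C9 methylene side of the ketone (a tert-alkyl/CH2 pattern) and deliver hydride to give the (S) carbinol under reagent control, catecholborane being too unreactive at low temperature to hydroborate the alkenes.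

Step 25
Reactants: 36 1-methyl-1H-imidazole-4-carbaldehyde; 37 malonic acid
Product: 39 (E)-N-methylurocanic acid, via alkylidenemalonic acid 38 (not isolated)
Conditions: pyridine, piperidine (cat.), 100 °C
Reagents that add atoms: none
Why: Knoevenagel–Doebner condensation with decarboxylation should give the (E) acrylic acid, the position of the N-methyl group being fixed by the starting aldehyde.

Step 26
Reactants: 35 C8 (S) alcohol; 39 (E)-N-methylurocanic acid
Product: 41 C8 urocanate, via mixed anhydride 40 (not isolated)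
Conditions: 39 (2 equiv), 2,4,6-Cl3C6H2COCl, Et3N, THF, rt; then 35, DMAP, PhMe, rt → 50 °C
Reagents that add atoms: none
Why: Yamaguchi esterification through the mixed anhydride and the acylpyridinium ion is strong enough to acylate the hindered secondary C8 hydroxyl next to quaternary C7, with retention at C8.

Step 27
Reactants: 41 C8 urocanate
Product: 42 primary alcohol
Conditions: Bu4NF, AcOH (1:1), THF, 0 °C → rt
Reagents that add atoms: none
Why: Acetic acid-buffered fluoride should remove the primary silyl ether without cleaving the urocanate ester or the methyl ketal.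

Step 28
Reactants: 42 primary alcohol
Product: 43 C3 aldehyde
Conditions: Dess–Martin periodinane, NaHCO3, CH2Cl2, 0 °C
Reagents that add atoms: none
Why: Buffered Dess–Martin oxidation gives the α-branched aldehyde under conditions mild enough to keep C3 from epimerising.

Step 29
Reactants: 43 C3 aldehyde
Product: 44 C3 carboxylic acid
Conditions: NaClO2, NaH2PO4, 2-methylbut-2-ene, t-BuOH/H2O, 0 °C → rt
Reagents that add atoms: sodium chlorite [Na+].[O-]Cl=O
Why: Pinnick oxidation converts the aldehyde to the acid, the alkene scavenger trapping hypochlorous acid before it can attack the ring alkenes or the imidazole.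

Step 30
Reactants: 44 C3 carboxylic acid
Product: 45 methyl ester methyl ketal
Conditions: Me3SiCHN2, MeOH/PhMe (1:4), 0 °C
Reagents that add atoms: (trimethylsilyl)diazomethane C[Si](C)(C)C=[N+]=[N-]
Why: Diazoalkane esterification methylates only the carboxylic acid under neutral conditions, which spares the urocanate and the stereocentre at C3.

Step 31
Reactants: 45 methyl ester methyl ketal
Product: 46 target CNP0113846.1
Conditions: camphorsulfonic acid (1.2 equiv), MeCN/H2O (5:1), rt
Reagents that add atoms: water O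
Why: Mild acid hydrolysis of the methyl ketal through the bridgehead-stabilised oxocarbenium ion should give the hemiketal with the C4 configuration held by the oxygen bridge, one equivalent of acid being taken up by the imidazole.

**Compound list**

1 | (S)-(+)-carvone, (5S)-2-methyl-5-(prop-1-en-2-yl)cyclohex-2-en-1-one | CC1=CC[C@@H](CC1=O)C(C)=C | starting material
2 | (S)-carvotanacetone, (5S)-2-methyl-5-(propan-2-yl)cyclohex-2-en-1-one | CC1=CC[C@@H](CC1=O)C(C)C | intermediate
3 | allyl bromide | C=CCBr | starting material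
4 | (5R,6R)-2-methyl-5-(propan-2-yl)-6-(prop-2-en-1-yl)cyclohex-2-en-1-one (allyl trans to isopropyl) | C=CC[C@@H]1[C@@H](C(C)C)CC=C(C)C1=O | intermediate
5 | epoxy ketone, 1-methyl-4-(propan-2-yl)-3-(prop-2-en-1-yl)-7-oxabicyclo[4.1.0]heptan-2-one, epoxide oxygen cis to allyl and trans to isopropyl | C=CC[C@@H]1[C@@H](C(C)C)C[C@@H]2O[C@]2(C)C1=O | intermediate
6 | hydrazone of 5 | C=CC[C@@H]1[C@@H](C(C)C)C[C@@H]2O[C@]2(C)C1=NN | intermediate
7 | ring A carbinol, (1S,4R,5R)-2-methyl-5-(propan-2-yl)-4-(prop-2-en-1-yl)cyclohex-2-en-1-ol (C12–OH cis to the C1 allyl arm, trans to C14 isopropyl) | C=CC[C@@H]1[C@@H](C(C)C)C[C@H](O)C(C)=C1 | intermediate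
8 | tert-butyldimethylsilyl ether of 7 | C=CC[C@@H]1[C@@H](C(C)C)C[C@H](O[Si](C)(C)C(C)(C)C)C(C)=C1 | intermediate
9 | 9-alkyl-9-borabicyclo[3.3.1]nonane from 8 (boron on the terminal carbon) | C(CC[C@@H]1[C@@H](C(C)C)C[C@H](O[Si](C)(C)C(C)(C)C)C(C)=C1)B1C2CCCC1CCC2 | intermediate
10 | 3-[4-(tert-butyldimethylsilyloxy)-3-methyl-6-(propan-2-yl)cyclohex-2-en-1-yl]propan-1-ol, ring configuration as in 7 | OCCC[C@@H]1[C@@H](C(C)C)C[C@H](O[Si](C)(C)C(C)(C)C)C(C)=C1 | intermediate
11 | 3-[4-(tert-butyldimethylsilyloxy)-3-methyl-6-(propan-2-yl)cyclohex-2-en-1-yl]propanoic acid | OC(=O)CC[C@@H]1[C@@H](C(C)C)C[C@H](O[Si](C)(C)C(C)(C)C)C(C)=C1 | intermediate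
12 | mixed anhydride of 11 with pivalic acid | CC(C)(C)C(=O)OC(=O)CC[C@@H]1[C@@H](C(C)C)C[C@H](O[Si](C)(C)C(C)(C)C)C(C)=C1 | intermediate
13 | ring A imide, (R)-4-benzyl-3-acyl-1,3-oxazolidin-2-one of acid 11 | O=C(CC[C@@H]1[C@@H](C(C)C)C[C@H](O[Si](C)(C)C(C)(C)C)C(C)=C1)N1[C@H](Cc2ccccc2)COC1=O | intermediate
14 | pyruvic acid | CC(=O)C(O)=O | starting material
15 | 2-(trimethylsilyl)ethyl 2-oxopropanoate | CC(=O)C(=O)OCC[Si](C)(C)C | intermediate
16 | 3,3-diethoxyprop-1-yne | C#CC(OCC)OCC | starting material
17 | 2-(trimethylsilyl)ethyl (S)-5,5-diethoxy-2-hydroxy-2-methylpent-3-ynoate | CCOC(OCC)C#C[C@](C)(O)C(=O)OCC[Si](C)(C)C | intermediate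
18 | 2-(trimethylsilyl)ethyl (S)-2-hydroxy-2-methyl-5-oxopent-3-ynoate | O=CC#C[C@](C)(O)C(=O)OCC[Si](C)(C)C | intermediate
19 | 2-(trimethylsilyl)ethyl (S)-2-methyl-5-oxo-2-(triethylsilyloxy)pent-3-ynoate | O=CC#C[C@](C)(O[Si](CC)(CC)CC)C(=O)OCC[Si](C)(C)C | intermediate
20 | (Z)-dibutylboron enolate of 13 | CCCCB(CCCC)O/C(=C\C[C@@H]1[C@@H](C(C)C)C[C@H](O[Si](C)(C)C(C)(C)C)C(C)=C1)N1[C@H](Cc2ccccc2)COC1=O | intermediate
21 | syn-aldol adduct: imide carbonyl on C3, secondary carbinol at C4, C5≡C6, C7(Me)(OSiEt3) carrying the 2-(trimethylsilyl)ethyl ester C8 | O=C([C@H](C[C@@H]1[C@@H](C(C)C)C[C@H](O[Si](C)(C)C(C)(C)C)C(C)=C1)[C@@H](O)C#C[C@](C)(O[Si](CC)(CC)CC)C(=O)OCC[Si](C)(C)C)N1[C@H](Cc2ccccc2)COC1=O | intermediate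
22 | 1,3-diol (C3 hydroxymethyl, C4 carbinol) from 21 | OC[C@H](C[C@@H]1[C@@H](C(C)C)C[C@H](O[Si](C)(C)C(C)(C)C)C(C)=C1)[C@@H](O)C#C[C@](C)(O[Si](CC)(CC)CC)C(=O)OCC[Si](C)(C)C | intermediate
23 | acetonide (2,2-dimethyl-1,3-dioxane over the C3 CH2–O and C4–O) of 22 | CC1(C)OC[C@H](C[C@@H]2[C@@H](C(C)C)C[C@H](O[Si](C)(C)C(C)(C)C)C(C)=C2)[C@H](C#C[C@](C)(O[Si](CC)(CC)CC)C(=O)OCC[Si](C)(C)C)O1 | intermediate
24 | seco acid: free C12–OH, free C7–OH, C8 carboxylic acid, acetonide retained | CC1(C)OC[C@H](C[C@@H]2[C@@H](C(C)C)C[C@H](O)C(C)=C2)[C@H](C#C[C@](C)(O)C(O)=O)O1 | intermediate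
25 | mixed anhydride of 24 with 2,4,6-trichlorobenzoic acid | CC1(C)OC[C@H](C[C@@H]2[C@@H](C(C)C)C[C@H](O)C(C)=C2)[C@H](C#C[C@](C)(O)C(=O)OC(=O)c2c(Cl)cc(Cl)cc2Cl)O1 | intermediate
26 | twelve-membered alkyne macrolactone (C8 carbonyl to C12 oxygen), acetonide, free C7–OH | CC1(C)OC[C@@H]2C[C@@H]3[C@@H](C(C)C)C[C@H](OC(=O)[C@@](C)(O)C#C[C@@H]2O1)C(C)=C3 | intermediate
27 | triol macrolactone (C3 CH2OH, C4–OH, C7–OH) | OC[C@@H]1C[C@@H]2[C@@H](C(C)C)C[C@H](OC(=O)[C@@](C)(O)C#C[C@@H]1O)C(C)=C2 | intermediate
28 | primary tert-butyldimethylsilyl ether of 27 | CC(C)(C)[Si](C)(C)OC[C@@H]1C[C@@H]2[C@@H](C(C)C)C[C@H](OC(=O)[C@@](C)(O)C#C[C@@H]1O)C(C)=C2 | intermediate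
29 | ynone macrolactone (C4 ketone, C5≡C6, C7–OH) | CC(C)(C)[Si](C)(C)OC[C@@H]1C[C@@H]2[C@@H](C(C)C)C[C@H](OC(=O)[C@@](C)(O)C#CC1=O)C(C)=C2 | intermediate
30 | cis-enone macrolactone (C5=C6 Z) | CC(C)(C)[Si](C)(C)OC[C@@H]1C[C@@H]2[C@@H](C(C)C)C[C@H](OC(=O)[C@@](C)(O)/C=C\C1=O)C(C)=C2 | intermediate
31 | bridged hemiketal lactone (C4–OH, oxygen bridge C4–O–C7) | CC(C)(C)[Si](C)(C)OC[C@@H]1C[C@@H]2[C@@H](C(C)C)C[C@H](OC(=O)[C@]3(C)C=C[C@@]1(O)O3)C(C)=C2 | intermediate
32 | methyl ketal lactone (C4–OMe) | CC(C)(C)[Si](C)(C)OC[C@@H]1C[C@@H]2[C@@H](C(C)C)C[C@H](OC(=O)[C@]3(C)C=C[C@@]1(OC)O3)C(C)=C2 | intermediate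
33 | macrocyclic allyl vinyl ether (C8 exocyclic methylene, oxygen bound to C12 of ring A) | CC(C)(C)[Si](C)(C)OC[C@@H]1C[C@@H]2[C@@H](C(C)C)C[C@H](OC(=C)[C@]3(C)C=C[C@@]1(OC)O3)C(C)=C2 | intermediate
34 | C8 ketone of the oxa-bridged ten-membered carbocycle (cis-fused to ring A, C11=C12) | CC(C)(C)[Si](C)(C)OC[C@@H]1C[C@@H]2[C@@H](C(C)C)CC=C(C)[C@@H]2CC(=O)[C@]2(C)C=C[C@@]1(OC)O2 | intermediate
35 | C8 (S) alcohol | CC(C)(C)[Si](C)(C)OC[C@@H]1C[C@@H]2[C@@H](C(C)C)CC=C(C)[C@@H]2C[C@H](O)[C@]2(C)C=C[C@@]1(OC)O2 | intermediate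
36 | 1-methyl-1H-imidazole-4-carbaldehyde | Cn1cnc(C=O)c1 | starting material
37 | malonic acid | OC(=O)CC(O)=O | starting material
38 | 2-[(1-methyl-1H-imidazol-4-yl)methylidene]propanedioic acid | Cn1cnc(C=C(C(O)=O)C(O)=O)c1 | intermediate
39 | (E)-3-(1-methyl-1H-imidazol-4-yl)prop-2-enoic acid | Cn1cnc(/C=C/C(O)=O)c1 | intermediate
40 | mixed anhydride of 39 with 2,4,6-trichlorobenzoic acid | Cn1cnc(/C=C/C(=O)OC(=O)c2c(Cl)cc(Cl)cc2Cl)c1 | intermediate
41 | C8 (E)-N-methylurocanate, C3 CH2OTBS, C4 methyl ketal | CC(C)(C)[Si](C)(C)OC[C@@H]1C[C@@H]2[C@@H](C(C)C)CC=C(C)[C@@H]2C[C@H](OC(=O)/C=C/c2cn(C)cn2)[C@]2(C)C=C[C@@]1(OC)O2 | intermediate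
42 | C3 hydroxymethyl compound | OC[C@@H]1C[C@@H]2[C@@H](C(C)C)CC=C(C)[C@@H]2C[C@H](OC(=O)/C=C/c2cn(C)cn2)[C@]2(C)C=C[C@@]1(OC)O2 | intermediate
43 | C3 aldehyde | O=C[C@@H]1C[C@@H]2[C@@H](C(C)C)CC=C(C)[C@@H]2C[C@H](OC(=O)/C=C/c2cn(C)cn2)[C@]2(C)C=C[C@@]1(OC)O2 | intermediate
44 | C3 carboxylic acid | OC(=O)[C@@H]1C[C@@H]2[C@@H](C(C)C)CC=C(C)[C@@H]2C[C@H](OC(=O)/C=C/c2cn(C)cn2)[C@]2(C)C=C[C@@]1(OC)O2 | intermediate
45 | C3 methyl ester, C4 methyl ketal | COC(=O)[C@@H]1C[C@@H]2[C@@H](C(C)C)CC=C(C)[C@@H]2C[C@H](OC(=O)/C=C/c2cn(C)cn2)[C@]2(C)C=C[C@@]1(OC)O2 | intermediate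
46 | CNP0113846.1: C3 methyl ester, C4 hemiketal, C8 (E)-N-methylurocanate (skeletal numbering 1R,3R,4R,7S,8S,10R,14R) | COC(=O)[C@@H]1C[C@@H]2[C@@H](C(C)C)CC=C(C)[C@@H]2C[C@H](OC(=O)/C=C/c2cn(C)cn2)[C@]2(C)C=C[C@@]1(O)O2 | target

**Step count and risks**

Total steps: 31. Longest linear sequence: 26 (steps 1–8, 13–24, 26–31).

Steps most likely to fail:

1. Step 23. The rigid oxygen-bridged bicycle may hold C9 too far from C10, so that the sigmatropic shift is slower than thermal loss of the enol ether (hydrolysis by adventitious acid, ionisation of the ketal). Fallback, from 28 back to the route at 34: the shift would be run on the flexible macrocycle before the oxygen bridge is closed. Compound 28 would be silylated at both free hydroxyls (Me3SiOTf, 2,6-lutidine, CH2Cl2, –78 °C) to the bis(trimethylsilyl) ether F1 and semi-hydrogenated (H2, Pd/CaCO3 poisoned with Pb(OAc)2, quinoline) to the cis-alkene lactone F2. Methylenation with Cp2Ti(μ-Cl)(μ-CH2)AlMe2 would give the enol ether F3, and heating in toluene the ring-contracted ketone F4. Citric acid in MeOH would free the diol ketone F5; Dess–Martin oxidation of its allylic C4 carbinol would give the cis-enone F6, which should close to the hemiketal ketone F7; MeOH with PPTS would then give 34.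

2. Step 17. Intermolecular acylation (diolide and oligomer formation) may outrun ring closure, because the linear C4–C5≡C6–C7 segment holds the activated carboxyl away from the C12 hydroxyl. Fallback, from 24 back to the route at 26: the alkyne would be bent before ring closure. Co2(CO)8 in CH2Cl2 would convert 24 into the hexacarbonyldicobalt alkyne complex F8; lactonisation under the conditions of step 17 would give the complexed macrolactone F9; Fe(NO3)3·9H2O in EtOH would release 26.

3. Step 10. Facial discrimination at the small methyl ketone may be poor, and the enolisable keto ester may self-condense under the amine and zinc salt, leaving C7 as a mixture or the yield low. Fallback, from 16 back to the route at 17: auxiliary control in place of catalyst control. (–)-8-Phenylmenthol would be acylated with pyruvoyl chloride and pyridine to (–)-8-phenylmenthyl pyruvate F10, whose ketone is shielded on one face by the phenyl ring. The bromomagnesium acetylide of 16 (EtMgBr, THF) would add at –78 °C to give the (S) tertiary alcohol ester F11. KOH in aqueous EtOH would give the hydroxy acid F12 with recovery of the auxiliary, and esterification with 2-(trimethylsilyl)ethanol (DCC, DMAP) would give 17.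

**Further compounds**

F1 | step 23 | bis(trimethylsilyl) ether of 28 | CC(C)(C)[Si](C)(C)OC[C@@H]1C[C@@H]2[C@@H](C(C)C)C[C@H](OC(=O)[C@@](C)(O[Si](C)(C)C)C#C[C@@H]1O[Si](C)(C)C)C(C)=C2
F2 | step 23 | cis-alkene lactone from F1 | CC(C)(C)[Si](C)(C)OC[C@@H]1C[C@@H]2[C@@H](C(C)C)C[C@H](OC(=O)[C@@](C)(O[Si](C)(C)C)/C=C\[C@@H]1O[Si](C)(C)C)C(C)=C2
F3 | step 23 | exocyclic enol ether from F2 | CC(C)(C)[Si](C)(C)OC[C@@H]1C[C@@H]2[C@@H](C(C)C)C[C@H](OC(=C)[C@@](C)(O[Si](C)(C)C)/C=C\[C@@H]1O[Si](C)(C)C)C(C)=C2
F4 | step 23 | ring-contracted ten-membered C8 ketone, C4 and C7 trimethylsilyl ethers | CC(C)(C)[Si](C)(C)OC[C@@H]1C[C@@H]2[C@@H](C(C)C)CC=C(C)[C@@H]2CC(=O)[C@@](C)(O[Si](C)(C)C)/C=C\[C@@H]1O[Si](C)(C)C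
F5 | step 23 | diol ketone (C4–OH, C7–OH, C8 ketone) | CC(C)(C)[Si](C)(C)OC[C@@H]1C[C@@H]2[C@@H](C(C)C)CC=C(C)[C@@H]2CC(=O)[C@@](C)(O)/C=C\[C@@H]1O
F6 | step 23 | cis-enone (C4 ketone, C7–OH, C8 ketone) | CC(C)(C)[Si](C)(C)OC[C@@H]1C[C@@H]2[C@@H](C(C)C)CC=C(C)[C@@H]2CC(=O)[C@@](C)(O)/C=C\C1=O
F7 | step 23 | hemiketal ketone (C4–OH, oxygen bridge, C8 ketone) | CC(C)(C)[Si](C)(C)OC[C@@H]1C[C@@H]2[C@@H](C(C)C)CC=C(C)[C@@H]2CC(=O)[C@]2(C)C=C[C@@]1(O)O2
F8 | step 17 | hexacarbonyldicobalt alkyne complex of 24 | CC1(C)OC[C@H](C[C@@H]2[C@@H](C(C)C)C[C@H](O)C(C)=C2)[C@H](C23[Co]4(=C=O)(=C=O)(=C=O)[Co]2(=C=O)(=C=O)(=C=O)C34[C@](C)(O)C(O)=O)O1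
F9 | step 17 | hexacarbonyldicobalt alkyne complex of 26 | CC1(C)OC[C@@H]2C[C@@H]3[C@@H](C(C)C)C[C@H](OC(=O)[C@@](C)(O)C45[Co]6(=C=O)(=C=O)(=C=O)[Co]4(=C=O)(=C=O)(=C=O)C56[C@@H]2O1)C(C)=C3
F10 | step 10 | (–)-8-phenylmenthyl pyruvate | CC(C)(c1ccccc1)[C@@H]1CC[C@@H](C)C[C@H]1OC(=O)C(C)=O
F11 | step 10 | (–)-8-phenylmenthyl (S)-5,5-diethoxy-2-hydroxy-2-methylpent-3-ynoate | CC(C)(c1ccccc1)[C@@H]1CC[C@@H](C)C[C@H]1OC(=O)[C@@](C)(O)C#CC(OCC)OCC
F12 | step 10 | (S)-5,5-diethoxy-2-hydroxy-2-methylpent-3-ynoic acid | CCOC(OCC)C#C[C@](C)(O)C(O)=O
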